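Substrate and product cannot be the whole of the south-west flask: at 1.33 min they read 29.4% and 15.6%, together 45.0% of the charge, so the rest stands in forms that no reading shows.

| setting | south-west | south | north | east | beta | theta | alpha |
|---|---|---|---|---|---|---|---|
| substrate | 0.26 M | 0.13 M | 0.20 M | 0.26 M | 0.26 M (fed, over 8.0 min) | 0.26 M | 0.26 M |
| reagent | 0.26 M | 0.26 M | 0.26 M | 0.13 M | 0.260 M | 0.260 M (fed, over 8.0 min) | 0.260 M |
| remark | run made earlier | run made earlier | run made earlier | run made earlier | all else is in the flask from the start; the feed brings no volume worth counting | all else is in the flask from the start; the feed brings no volume worth counting | everything together at the start |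
| time |  |  |  |  | 12 min | 12 min | 12 min |

1. the flask that comes out highest in amount of product, in percent of the substrate charged, or "all alike" when all lie within 1.5 percentage points (beta / theta / alpha / all alike)
2. product at the end, in percent of the substrate charged, beta
3. product at the end, in percent of the substrate charged, theta
4. product at the end, in percent of the substrate charged, alpha

- a reading of substrate is of its free form alone

| run | time / min | product / % | substrate / % |
|---|---|---|---|
| south-west | 1.33 | 15.6 | 29.4 |
| south-west | 3.00 | 27.7 | 26.0 |
| south-west | 4.00 | 34.0 | 25.1 |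
| south-west | 6.00 | 43.3 | 21.4 |
| south-west | 8.00 | 51.4 | 19.0 |
| south | 0.667 | 10.9 | 30.9 |
| south | 2.00 | 24.0 | 24.6 |
| south | 3.00 | 31.1 | 22.2 |
| south | 5.00 | 45.0 | 17.9 |
| south | 8.00 | 59.4 | 13.5 |
| north | 0.667 | 10.7 | 31.7 |
| north | 2.00 | 21.7 | 25.7 |
| north | 3.00 | 29.0 | 24.1 |
| north | 5.00 | 41.6 | 20.6 |
| north | 8.00 | 54.0 | 17.0 |
| east | 0.500 | 4.1 | 41.8 |
| east | 1.00 | 7.8 | 38.0 |
| east | 2.00 | 10.8 | 36.6 |
| east | 4.00 | 18.1 | 33.3 |
| east | 8.00 | 30.2 | 30.8 |

(standard deviation of a reading: 0.5 percentage points)

Alpha repeats the south-west charges for longer, so the south-west table is the one to read. Free substrate, as a share of what is not yet product, reads 0.380 at 4.00 min and 0.391 at 8.00 min: a nearly steady fraction. Free reagent is not read; taken as a steady fraction too, with equal charges the rate follows the square of the unreacted share, so the reciprocal of that share should climb straight with time. It reads 1.52 at 4.00 min and 2.06 at 8.00 min.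

Its rise per minute, divided by the charge, is the clock constant, an apparent second-order rate constant, read here from these two scattered points as 0.522 M⁻¹ min⁻¹. Integrated for unequal charges, it gives 59.0% for the south run at 8.00 min, read as 59.4%, and 29.5% for the east run, read as 30.2%.

Run on to 12 min, the clock gives alpha 61.5%. A steady feed delivers its charge on average at half of 8.0 min, so in this rough reckoning beta and theta each count as a batch aged 8.00 min, and the south-west table reads 51.4% there, lower than the clock's figure for alpha.

The forecast names alpha, with 51% for beta, 52% for theta and 62% for alpha, holding that “Feeding either one simply keeps concentrations low during the feed and loses time”.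

The flasks give 50.5% for beta, 50.0% for theta and 61.6% for alpha, so alpha comes out highest.

    substrate + reagent ⇌ intermediate A (K = 6.60 M⁻¹, k = 0.460 M⁻¹ s⁻¹)
    substrate ⇌ intermediate B (K = 1.10, k = 0.0350 s⁻¹)
    substrate + reagent → product (k = 0.0410 M⁻¹ s⁻¹)
    reagent ⇌ dormant form (K = 0.420, k = 0.0240 s⁻¹)

Alpha's 61.6% puts the reciprocal at 2.60, against 2.60 from the clock, and alpha is still running at 12 min, with 95.7% product at 120 min. A neighbour of alpha holds 0.065 M of substrate, a quarter of alpha's charge, with reagent kept at 0.260 M. There 0.522 M⁻¹ min⁻¹ gives 76.1% at 12 min, and the neighbour gives 76.6% product, with 55.6% of its reagent charge left.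

The earlier runs and the new flask come from a simulation for substances that don't exist, noise included.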